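**Retrosynthetic overview**
- Feature: the ketone carbons C4 and C4'' are 1,4-related through the C3–C3'' bond, and C3 is β to the C4'' carbonyl. An acyl anion at C4 adding to an exocyclic C3=C3''–C4''=O enone therefore forges C3–C4 and closes the pyranone ring (O1–C2–C3–C4–C4a–C8a) of the 4-methoxyphenyl half.
- Disconnections: five O-benzyl groups (hydrogenolysis), then C3–C4 (intramolecular Stetter) back to a salicylaldehyde (S)-ether of an (E)-3-ylidene flavanone.
- The C2–O ether bond comes from Mitsunobu inversion of an (R)-allylic alcohol with 2,4-bis(benzyloxy)-6-hydroxybenzaldehyde. The alcohol comes from CBS reduction of an enedione made by Mukaiyama aldol and dehydration from the benzylated (2S)-flavanone and 4-methoxyphenylglyoxal.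
- The (2S)-flavanone comes from rhodium-catalysed asymmetric arylation of 5,7-bis(benzyloxy)chromone.
- Ring order: pyranone ring of the hydroxyphenyl half first (steps 1–2), pyranone ring of the methoxyphenyl half last (step 8); all benzene rings are bought.

Key step: step 8

**Remarks on the chemistry**
- The benzylated (2S)-flavanone is made by asymmetric arylation of a chromone and not by benzylating (2S)-naringenin, because base strong enough to alkylate the hydrogen-bonded 5-OH opens the pyranone to the chalcone and erodes C2.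
- Catalyst for step 5: either the trisubstituted alkenyl arm, whose C2'' methine crowds the neighbouring carbonyl lone pair, or the anisyl group may act as the larger ketone substituent, so the Me-CBS antipode that leads to the (R)-carbinol is assigned by a test reaction.
- Catalyst for step 8: the aminoindanol triazolium salt is used as the antipode that reinforces the substrate's own facial bias.
- Descriptor note: C2'' of the hydroxyphenyl half reads S in 5, 9, 16 and 17 but R in the 3-ylidene compounds 11, 12 and 15, through a priority change only; the spatial arrangement is the same throughout.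

**Route**

Step 1
Reactants: 1 1-[2,4-bis(benzyloxy)-6-hydroxyphenyl]ethan-1-one
Product: 3 5,7-bis(benzyloxy)-4H-chromen-4-one, via enaminone 2 (not isolated)
Conditions: Me2NCH(OMe)2, PhMe, 100 °C; then conc. HCl, CH2Cl2, rt
Reagents that add atoms: N,N-dimethylformamide dimethyl acetal, COC(OC)N(C)C
Why: Enaminone formation at the acetyl group followed by acid-promoted cyclisation of the ortho-phenol with loss of dimethylamine is the standard chromone synthesis from 2-hydroxyacetophenones, and the benzyl ethers should tolerate it.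

Step 2
Reactants: 3 5,7-bis(benzyloxy)-4H-chromen-4-one; 4 [4-(benzyloxy)phenyl]boronic acid
Product: 5 (2S)-5,7-bis(benzyloxy)-2-[4-(benzyloxy)phenyl]chroman-4-one
Conditions: [Rh(OH)(cod)]2 (2.5 mol%), (S)-MeO-F12-BIPHEP [(S)-6,6'-dimethoxy-2,2'-bis{bis(3,4,5-trifluorophenyl)phosphino}biphenyl] (5.5 mol%), PhMe/H2O, rt
Reagents that add atoms: none
Why: Hayashi–Miyaura asymmetric 1,4-addition of an arylboronic acid to a chromone under neutral conditions at room temperature should give the flavanone without chalcone formation, the (S)-biaryl bisphosphine delivering the aryl group to the face that sets C2 as S by the usual quadrant model for cyclic enones.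

Step 3
Reactants: 5 (2S)-5,7-bis(benzyloxy)-2-[4-(benzyloxy)phenyl]chroman-4-one; 6 4-methoxyphenylglyoxal
Product: 9 (2S)-5,7-bis(benzyloxy)-2-[4-(benzyloxy)phenyl]-3-[1-hydroxy-2-(4-methoxyphenyl)-2-oxoethyl]chroman-4-one (diastereomer mixture at C3 and the carbinol carbon), via silyl enol ether 7 (not isolated), via aldol silyl ether 8 (not isolated)
Conditions: TMSOTf, Et3N, CH2Cl2, 0 °C; filter through Celite in PhMe and concentrate; then 6 (dried azeotropically from its hydrate), Sc(OTf)3 (10 mol%), CH2Cl2, −78 °C; 1 M HCl, THF, 0 °C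
Reagents that add atoms: none
Why: Mukaiyama aldol addition of the flavanone silyl enol ether to the formyl carbon of the glyoxal, which is far more electrophilic than its ketone, avoids a free metal enolate that would open the pyranone by β-elimination, and the two new centres need no control because both become sp2 in step 4.

Step 4
Reactants: 9 (2S)-5,7-bis(benzyloxy)-2-[4-(benzyloxy)phenyl]-3-[1-hydroxy-2-(4-methoxyphenyl)-2-oxoethyl]chroman-4-one
Product: 11 (2R,3E)-5,7-bis(benzyloxy)-2-[4-(benzyloxy)phenyl]-3-[2-(4-methoxyphenyl)-2-oxoethylidene]chroman-4-one, via mesylate 10 (not isolated)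
Conditions: MsCl, Et3N, CH2Cl2, −20 to 0 °C, dark
Reagents that add atoms: none
Why: Mesylation and E1cB elimination through the C4'' enol should give the conjugated enedione as the more stable E isomer (the two carbonyl carbons trans across the double bond), the mesylate leaving far faster than the ring aryloxide.

Step 5
Reactants: 11 (2R,3E)-5,7-bis(benzyloxy)-2-[4-(benzyloxy)phenyl]-3-[2-(4-methoxyphenyl)-2-oxoethylidene]chroman-4-one
Product: 12 (2R,3E)-5,7-bis(benzyloxy)-2-[4-(benzyloxy)phenyl]-3-[(2R)-2-hydroxy-2-(4-methoxyphenyl)ethylidene]chroman-4-one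
Conditions: 2-methyl-CBS-oxazaborolidine (0.5 equiv, antipode that gives the (R)-carbinol), catecholborane (1.5 equiv), PhMe, −78 °C; MeOH quench; chromatographic removal of the minor carbinol epimer
Reagents that add atoms: none
Why: Corey–Bakshi–Shibata 1,2-reduction should take the aroyl ketone in preference to the C4'' carbonyl, which is a vinylogous ester shielded by the peri benzyloxy group, with the oxazaborolidine setting the carbinol centre as R and the fixed C2'' centre making the minor epimer a separable diastereomer.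

Step 6
Reactants: 13 2,4,6-trihydroxybenzaldehyde
Product: 14 2,4-bis(benzyloxy)-6-hydroxybenzaldehyde
Conditions: BnBr (2.05 equiv), K2CO3, DMF, 0 °C to rt
Reagents that add atoms: benzyl bromide, BrCc1ccccc1
Why: Williamson etherification should stop at the dibenzyl ether because the last ortho-hydroxyl, hydrogen-bonded to the formyl group, is the least nucleophilic of the three.

Step 7
Reactants: 12 (2R,3E)-5,7-bis(benzyloxy)-2-[4-(benzyloxy)phenyl]-3-[(2R)-2-hydroxy-2-(4-methoxyphenyl)ethylidene]chroman-4-one; 14 2,4-bis(benzyloxy)-6-hydroxybenzaldehyde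
Product: 15 2,4-bis(benzyloxy)-6-{(1S)-2-[(2R,3E)-5,7-bis(benzyloxy)-2-[4-(benzyloxy)phenyl]-4-oxochroman-3-ylidene]-1-(4-methoxyphenyl)ethoxy}benzaldehyde
Conditions: PPh3, DIAD (slow addition), PhMe, −20 to 0 °C
Reagents that add atoms: none
Why: Mitsunobu etherification with the acidic salicylaldehyde phenol should proceed by SN2 inversion (R to S) at the carbinol carbon, the SN2' path being closed because C3'' is fully substituted and ionisation being disfavoured by the electron-poor enone and the non-polar solvent.

Step 8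
Reactants: 15 2,4-bis(benzyloxy)-6-{(1S)-2-[(2R,3E)-5,7-bis(benzyloxy)-2-[4-(benzyloxy)phenyl]-4-oxochroman-3-ylidene]-1-(4-methoxyphenyl)ethoxy}benzaldehyde
Product: 16 (2S,3R)-5,7-bis(benzyloxy)-3-[(2S,3R)-5,7-bis(benzyloxy)-2-[4-(benzyloxy)phenyl]-4-oxochroman-3-yl]-2-(4-methoxyphenyl)chroman-4-one
Conditions: cis-2-(pentafluorophenyl)-5a,10b-dihydro-4H,6H-indeno[2,1-b][1,2,4]triazolo[4,3-d][1,4]oxazin-2-ium tetrafluoroborate (20 mol%, matched enantiomer), KN(SiMe3)2 (18 mol%), PhMe, 0 °C to rt; AcOH quench
Reagents that add atoms: none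
Why: The triazolylidene adds to the formyl group and proton transfer gives the hydroxy-enamine (acyl anion equivalent), whose nucleophilic carbon, the future C4, attacks C3, the β-carbon of the exocyclic C3=C3''–C4''=O enone; collapse of the adduct releases the carbene and the C4 ketone, and the C4'' enolate is protonated at C3''. This is the intramolecular asymmetric Stetter reaction of salicylaldehyde-derived ethers onto trisubstituted Michael acceptors, exocyclic alkylidene ketones included, which is known to give 2,3-disubstituted chroman-4-ones. The pyranone ring O1–C2–C3–C4–C4a–C8a closes in the 6-exo-trig mode, the C3=C3'' bond lying outside the new ring. C3 (R) is set by substrate and catalyst together: A(1,3) strain holds the C2–H bond in the plane of the (E)-alkene, so the tethering oxygen and with it the acyl anion sit on one face and the anisyl group on the other, which leads to the 2,3-trans ring, and the matched catalyst antipode should reinforce this face. C3'' (R) is set in the protonation: delivery of the proton from the tetrahedral intermediate to the enolate on the face of C–C bond formation (net syn addition across the E-alkene) gives 3''R, which is also the thermodynamically preferred 2'',3''-trans arrangement that enolisation would reach should the cis epimer form. The step needs conjugate addition to outrun base-induced migration of the exocyclic double bond into the ring and β-elimination of either aryloxide, which the use of less base than azolium salt (no free strong base) and the non-polar solvent are meant to secure.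

Step 9
Reactants: 16 (2S,3R)-5,7-bis(benzyloxy)-3-[(2S,3R)-5,7-bis(benzyloxy)-2-[4-(benzyloxy)phenyl]-4-oxochroman-3-yl]-2-(4-methoxyphenyl)chroman-4-one
Product: 17 (2S,3R)-5,7-dihydroxy-3-[(2S,3R)-5,7-dihydroxy-2-(4-hydroxyphenyl)-4-oxochroman-3-yl]-2-(4-methoxyphenyl)chroman-4-one (CNP0196568.1)
Conditions: H2 (1 atm), 10% Pd/C, EtOAc/MeOH, rt
Reagents that add atoms: none
Why: Catalytic hydrogenolysis should cleave the five aryl benzyl ethers much faster than the benzylic C2–O ring bonds, leaving the ketones, the methyl ether and all four stereocentres untouched.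

**Compound list**
1 | 1-[2,4-bis(benzyloxy)-6-hydroxyphenyl]ethan-1-one | CC(=O)c1c(O)cc(OCc2ccccc2)cc1OCc1ccccc1 | starting material
2 | (E)-1-[2,4-bis(benzyloxy)-6-hydroxyphenyl]-3-(dimethylamino)prop-2-en-1-one | CN(C)/C=C/C(=O)c1c(O)cc(OCc2ccccc2)cc1OCc1ccccc1 | intermediate
3 | 5,7-bis(benzyloxy)-4H-chromen-4-one | O=c1ccoc2cc(OCc3ccccc3)cc(OCc3ccccc3)c12 | intermediate
4 | [4-(benzyloxy)phenyl]boronic acid | OB(O)c1ccc(OCc2ccccc2)cc1 | starting material
5 | (2S)-5,7-bis(benzyloxy)-2-[4-(benzyloxy)phenyl]chroman-4-one | O=C1C[C@@H](c2ccc(OCc3ccccc3)cc2)Oc2cc(OCc3ccccc3)cc(OCc3ccccc3)c12 | intermediate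
6 | 4-methoxyphenylglyoxal | COc1ccc(C(=O)C=O)cc1 | starting material
7 | (2S)-5,7-bis(benzyloxy)-2-[4-(benzyloxy)phenyl]-4-(trimethylsilyloxy)-2H-chromene | C[Si](C)(C)OC1=C[C@@H](c2ccc(OCc3ccccc3)cc2)Oc2cc(OCc3ccccc3)cc(OCc3ccccc3)c12 | intermediate
8 | trimethylsilyl ether of 9 (diastereomer mixture) | COc1ccc(C(=O)C(O[Si](C)(C)C)C2C(=O)c3c(OCc4ccccc4)cc(OCc4ccccc4)cc3O[C@@H]2c2ccc(OCc3ccccc3)cc2)cc1 | intermediate
9 | (2S)-5,7-bis(benzyloxy)-2-[4-(benzyloxy)phenyl]-3-[1-hydroxy-2-(4-methoxyphenyl)-2-oxoethyl]chroman-4-one (diastereomer mixture) | COc1ccc(C(=O)C(O)C2C(=O)c3c(OCc4ccccc4)cc(OCc4ccccc4)cc3O[C@@H]2c2ccc(OCc3ccccc3)cc2)cc1 | intermediate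
10 | methanesulfonate of 9 (diastereomer mixture) | COc1ccc(C(=O)C(OS(C)(=O)=O)C2C(=O)c3c(OCc4ccccc4)cc(OCc4ccccc4)cc3O[C@@H]2c2ccc(OCc3ccccc3)cc2)cc1 | intermediate
11 | (2R,3E)-5,7-bis(benzyloxy)-2-[4-(benzyloxy)phenyl]-3-[2-(4-methoxyphenyl)-2-oxoethylidene]chroman-4-one | COc1ccc(C(=O)/C=C2/C(=O)c3c(OCc4ccccc4)cc(OCc4ccccc4)cc3O[C@@H]2c2ccc(OCc3ccccc3)cc2)cc1 | intermediate
12 | (2R,3E)-5,7-bis(benzyloxy)-2-[4-(benzyloxy)phenyl]-3-[(2R)-2-hydroxy-2-(4-methoxyphenyl)ethylidene]chroman-4-one | COc1ccc([C@H](O)/C=C2/C(=O)c3c(OCc4ccccc4)cc(OCc4ccccc4)cc3O[C@@H]2c2ccc(OCc3ccccc3)cc2)cc1 | intermediate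
13 | 2,4,6-trihydroxybenzaldehyde | O=Cc1c(O)cc(O)cc1O | starting material
14 | 2,4-bis(benzyloxy)-6-hydroxybenzaldehyde | O=Cc1c(O)cc(OCc2ccccc2)cc1OCc1ccccc1 | intermediate
15 | 2,4-bis(benzyloxy)-6-{(1S)-2-[(2R,3E)-5,7-bis(benzyloxy)-2-[4-(benzyloxy)phenyl]-4-oxochroman-3-ylidene]-1-(4-methoxyphenyl)ethoxy}benzaldehyde | COc1ccc([C@@H](Oc2cc(OCc3ccccc3)cc(OCc3ccccc3)c2C=O)/C=C2/C(=O)c3c(OCc4ccccc4)cc(OCc4ccccc4)cc3O[C@@H]2c2ccc(OCc3ccccc3)cc2)cc1 | intermediate
16 | (2S,3R)-5,7-bis(benzyloxy)-3-[(2S,3R)-5,7-bis(benzyloxy)-2-[4-(benzyloxy)phenyl]-4-oxochroman-3-yl]-2-(4-methoxyphenyl)chroman-4-one | COc1ccc([C@H]2Oc3cc(OCc4ccccc4)cc(OCc4ccccc4)c3C(=O)[C@@H]2[C@H]2C(=O)c3c(OCc4ccccc4)cc(OCc4ccccc4)cc3O[C@@H]2c2ccc(OCc3ccccc3)cc2)cc1 | intermediate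
17 | (2S,3R)-5,7-dihydroxy-3-[(2S,3R)-5,7-dihydroxy-2-(4-hydroxyphenyl)-4-oxochroman-3-yl]-2-(4-methoxyphenyl)chroman-4-one | COc1ccc([C@H]2Oc3cc(O)cc(O)c3C(=O)[C@@H]2[C@H]2C(=O)c3c(O)cc(O)cc3O[C@@H]2c2ccc(O)cc2)cc1 | target

**Step count and risks**

Total step count: 9. Longest linear sequence: 8 steps (1, 2, 3, 4, 5, 7, 8, 9); step 6 is the side branch.

Steps most likely to fail:

1. Step 8 (Stetter closure).
   - What may go wrong: slow carbene addition to the doubly ortho-alkoxylated, electron-rich aldehyde; base-induced migration of the exocyclic double bond into the pyranone ring before C–C bond formation; poor facial selectivity, because the tether has to approach the alkene face that also carries the pseudoaxial C2'' aryl group; protonation at C3'' on the wrong face.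
   - Fallback: this sets out from 15 and returns at 16, replacing the carbene umpolung by an acyl radical conjugate addition. Pinnick oxidation of the formyl group (NaClO2, NaH2PO4, 2-methyl-2-butene, t-BuOH/H2O) should give 2,4-bis(benzyloxy)-6-{(1S)-2-[(2R,3E)-5,7-bis(benzyloxy)-2-[4-(benzyloxy)phenyl]-4-oxochroman-3-ylidene]-1-(4-methoxyphenyl)ethoxy}benzoic acid F1. Treatment with PhSeSePh and PBu3 should convert it into the Se-phenyl selenoester F2. Bu3SnH and AIBN in benzene at 80 °C should then generate the aroyl radical, which closes 6-exo-trig onto C3 of the enone under the same A(1,3) control but without catalyst bulk; the C3'' radical takes a hydrogen atom from the stannane to give 16, any 2'',3''-cis epimer being equilibrated by enolisation.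

2. Step 7 (Mitsunobu etherification).
   - What may go wrong: partial ionisation of the activated 4-methoxybenzylic carbinol, eroding the inversion, and sluggish reaction of the hydrogen-bonded phenol.
   - Fallback: this sets out from 11 and returns at 15, using net retention in place of inversion. Reduction of 11 with the enantiomeric oxazaborolidine (or the separation described for step 5) gives the (S)-carbinol epimer F3. Methyl chloroformate and pyridine in CH2Cl2 should convert it into the (S)-methyl carbonate F4. Tsuji–Trost etherification with 14 and Pd(PPh3)4 in THF should ionise the carbonate with inversion, and phenoxide attack at the anisyl-bearing allyl terminus with a second inversion should give the (S)-ether 15 with the enone conjugation kept.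

3. Step 5 (CBS reduction).
   - What may go wrong: low facial selectivity, since aryl and alkenyl substituents are of similar size, and competing conjugate reduction of the enedione.
   - Fallback: this sets out from 11 and returns at 12, replacing catalyst control by separation and recycling. Luche reduction (NaBH4, CeCl3·7H2O, MeOH/THF, −78 °C) should give 12 together with its carbinol epimer, (2R,3E)-5,7-bis(benzyloxy)-2-[4-(benzyloxy)phenyl]-3-[(2S)-2-hydroxy-2-(4-methoxyphenyl)ethylidene]chroman-4-one F3. The two are diastereomers because C2'' is fixed and should separate on silica; F3 is oxidised back to 11 with MnO2 in CH2Cl2 and recycled.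

**Further compounds**
F1 | step 8 | 2,4-bis(benzyloxy)-6-{(1S)-2-[(2R,3E)-5,7-bis(benzyloxy)-2-[4-(benzyloxy)phenyl]-4-oxochroman-3-ylidene]-1-(4-methoxyphenyl)ethoxy}benzoic acid | COc1ccc([C@@H](Oc2cc(OCc3ccccc3)cc(OCc3ccccc3)c2C(=O)O)/C=C2/C(=O)c3c(OCc4ccccc4)cc(OCc4ccccc4)cc3O[C@@H]2c2ccc(OCc3ccccc3)cc2)cc1
F2 | step 8 | Se-phenyl selenoester of F1 | COc1ccc([C@@H](Oc2cc(OCc3ccccc3)cc(OCc3ccccc3)c2C(=O)[Se]c2ccccc2)/C=C2/C(=O)c3c(OCc4ccccc4)cc(OCc4ccccc4)cc3O[C@@H]2c2ccc(OCc3ccccc3)cc2)cc1
F3 | step 5 | (2R,3E)-5,7-bis(benzyloxy)-2-[4-(benzyloxy)phenyl]-3-[(2S)-2-hydroxy-2-(4-methoxyphenyl)ethylidene]chroman-4-one | COc1ccc([C@@H](O)/C=C2/C(=O)c3c(OCc4ccccc4)cc(OCc4ccccc4)cc3O[C@@H]2c2ccc(OCc3ccccc3)cc2)cc1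
F4 | step 7 | methyl carbonate of F3, (S) at the carbinol carbon | COc1ccc([C@@H](OC(=O)OC)/C=C2/C(=O)c3c(OCc4ccccc4)cc(OCc4ccccc4)cc3O[C@@H]2c2ccc(OCc3ccccc3)cc2)cc1
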